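**Plan**
1. Retrosynthesis (isochromene numbering): cut C7–C8 (Claisen), O2–C1 (lactone) and C4a–C8a (conjugate addition). C8a, which carries both carbonyl carbons C1 and C8, is a malonate carbon, and C4a–C4–C3(=O)–CH3 is an alkynone.
2. This leaves dimethyl malonate and the acyclic ynedione EtC(=O)–C5(Me)(farnesyl)–C≡C–C(=O)Me. Further cuts: the alkynone acyl bond, C4a≡C4 (ester → alkyne), C5–CH3 and C5–CH2(farnesyl).
3. Enabling feature: C5 is fully substituted, so the C6 ketone can enolise only at C7. C7 lies six atoms from the ester carbon C8, which sits cis to C5 on the C4a=C8a bond of the pyranone ring.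
4. Forward: two alkylations, ester → alkyne → alkynone, carbinol → ketone; then in one flask the pyranone ring (C4a–C8a, O2–C1) and, last, the carbocycle by the C7–C8 closure.
5. Stereochemistry: the only stereocentre (C5, S) comes from two Fráter–Seebach alkylations of methyl (S)-3-hydroxypentanoate (farnesyl first, methyl second). The carbinol centre that controls it is erased on oxidation to the C6 ketone.

Key step: step 8

Remark: "farnesyl" stands for (2E,6E)-3,7,11-trimethyldodeca-2,6,10-trien-1-yl throughout; the target is taken as the 8-hydroxy-6-oxo tautomer drawn, and the three starting materials are taken as purchased.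

Step 1
Reactants: 1 methyl (3S)-3-hydroxypentanoate; 2 (2E,6E)-farnesyl bromide
Product: 3 methyl (2S,3S)-3-hydroxy-2-farnesylpentanoate
Conditions: LiN(i-Pr)2 (2.2 equiv), THF, −78 → −20 °C; then 2, −78 → 0 °C
Reagents that add atoms: none
Why: Fráter–Seebach alkylation, in which the chelated lithium alkoxide–enolate dianion should take the primary allylic bromide (SN2) on the face anti to the ethyl group of the carbinol carbon, giving the 2,3-anti product with (2S) configuration.

Step 2
Reactants: 3 methyl (2S,3S)-3-hydroxy-2-farnesylpentanoate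
Product: 4 methyl (2R,3S)-3-hydroxy-2-methyl-2-farnesylpentanoate
Conditions: LiN(i-Pr)2 (2.5 equiv), THF, −78 → −10 °C; then MeI, DMPU, −78 → 0 °C
Reagents that add atoms: iodomethane, CI
Why: second Fráter–Seebach alkylation, in which the dianion of the α-branched hydroxy ester should again be attacked on the face anti to the C3 ethyl group, so that methyl enters where farnesyl entered before and the quaternary centre is set as (2R) (the future C5 of the target) under control of the C3 carbinol.

Step 3
Reactants: 4 methyl (2R,3S)-3-hydroxy-2-methyl-2-farnesylpentanoate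
Product: 5 methyl (2R,3S)-2-methyl-3-(triethylsilyloxy)-2-farnesylpentanoate
Conditions: Et3SiOTf, 2,6-lutidine, CH2Cl2, −78 → 0 °C
Reagents that add atoms: triethylsilyl trifluoromethanesulfonate, CC[Si](CC)(CC)OS(=O)(=O)C(F)(F)F
Why: silylation of a hindered secondary alcohol with a silyl triflate and a hindered pyridine base, which blocks retro-aldol cleavage at the aldehyde stage and holds C3 at the alcohol level until the ketone is needed.

Step 4
Reactants: 5 methyl (2R,3S)-2-methyl-3-(triethylsilyloxy)-2-farnesylpentanoate
Product: 7 (3S,4S)-3-methyl-4-(triethylsilyloxy)-3-farnesylhex-1-yne, via aldehyde 6 (not isolated)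
Conditions: i-Bu2AlH (1.2 equiv), CH2Cl2, −78 °C; then MeOH, K2CO3, dimethyl (1-diazo-2-oxopropyl)phosphonate, −78 °C → rt
Reagents that add atoms: dimethyl (1-diazo-2-oxopropyl)phosphonate (Ohira–Bestmann reagent), COP(=O)(OC)C(=[N+]=[N-])C(C)=O
Why: one-flask partial reduction of the ester (the aluminium hemiacetal is stable at −78 °C) followed by Seyferth–Gilbert homologation with the Ohira–Bestmann reagent, in which the aldehyde has no α-hydrogen and so cannot epimerise (the descriptor changes from R to S only because the alkyne ranks below the carbinol carbon).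

Step 5
Reactants: 7 (3S,4S)-3-methyl-4-(triethylsilyloxy)-3-farnesylhex-1-yne
Product: 8 (5S,6S)-5-methyl-6-(triethylsilyloxy)-5-farnesyloct-3-yn-2-one
Conditions: n-BuLi, THF, −78 °C; then MeC(O)N(OMe)Me, −78 → 0 °C
Reagents that add atoms: N-methoxy-N-methylacetamide, CC(=O)N(C)OC
Why: acylation of the lithium acetylide with a Weinreb amide, whose chelated tetrahedral adduct should prevent over-addition and release the alkynone only on work-up.

Step 6
Reactants: 8 (5S,6S)-5-methyl-6-(triethylsilyloxy)-5-farnesyloct-3-yn-2-one
Product: 9 (5S,6S)-6-hydroxy-5-methyl-5-farnesyloct-3-yn-2-one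
Conditions: HF·pyridine, THF, 0 °C → rt
Reagents that add atoms: none
Why: fluoride cleavage of the triethylsilyl ether under mildly acidic conditions that should leave the alkynone and the trisubstituted alkenes of the farnesyl chain untouched.

Step 7
Reactants: 9 (5S,6S)-6-hydroxy-5-methyl-5-farnesyloct-3-yn-2-one
Product: 10 (5S)-5-methyl-5-farnesyloct-3-yne-2,6-dione
Conditions: Dess–Martin periodinane, CH2Cl2, 0 °C → rt
Reagents that add atoms: none
Why: Dess–Martin oxidation of the secondary alcohol to the ethyl ketone, which erases the control stereocentre and cannot touch the quaternary centre because it has no α-hydrogen.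

Step 8
Reactants: 10 (5S)-5-methyl-5-farnesyloct-3-yne-2,6-dione; 11 dimethyl malonate
Product: 14 (5S)-8-hydroxy-3,5,7-trimethyl-5-farnesyl-1H-isochromene-1,6(5H)-dione (target), via alkylidene malonate 12 (not isolated), via pyranone ester 13 (not isolated)
Conditions: 11 (1.3 equiv), NaH (1.3 equiv), THF, 0 °C; then 10, 0 → 55 °C; then cold 0.5 M HCl
Reagents that add atoms: none
Why: Proposed new method: sodium dimethyl malonate adds to the alkynone carbon next to the quaternary centre (future C4a), the dienolate closes the pyranone by attack of its enolate oxygen on the ester cis to it (6-exo-trig lactonisation, loss of methoxide), and that methoxide enolises the propanoyl group at its only α-CH2 (C7), whose carbon attacks the remaining ester (C8) in a 6-(enolendo)-exo-trig Claisen (Dieckmann-type) closure. The closest known reaction types are the synthesis of 2-oxo-2H-pyran-3-carboxylates from alkynyl ketones and malonates and the Dieckmann-type closure of ortho-(2-oxoalkyl)benzoates to 4,4-dialkylnaphthalene-1,3-diones; their union in one flask is the new element. No stereocentre is formed: C5 is quaternary, has no α-hydrogen and should pass through unchanged. The step needs site selectivity, and the substrate secures it: the alkynone β-carbon is the only soft electrophile, each malonate ester has exactly one partner within reach (the one cis to the enolate arm lactonises, the one cis to C5 faces the ketone, and the lactone carbonyl is held trans to C5), and the ketone can enolise only toward C7. O-acylation and 1,2-additions are reversible, whereas the product is a vinylogous acid that is deprotonated at once, so the sequence should drain into its sodium enolate, which cold dilute acid converts into the 8-hydroxy-6-oxo tautomer held by a hydrogen bond to the lactone carbonyl.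

**Compound list**
1 | methyl (3S)-3-hydroxypentanoate | CC[C@H](O)CC(=O)OC | starting material
2 | (2E,6E)-farnesyl bromide | BrC/C=C(\C)CC/C=C(\C)CCC=C(C)C | starting material
3 | methyl (2S,3S)-3-hydroxy-2-farnesylpentanoate | CC[C@H](O)[C@H](C/C=C(\C)CC/C=C(\C)CCC=C(C)C)C(=O)OC | intermediate
4 | methyl (2R,3S)-3-hydroxy-2-methyl-2-farnesylpentanoate | CC[C@H](O)[C@@](C)(C/C=C(\C)CC/C=C(\C)CCC=C(C)C)C(=O)OC | intermediate
5 | methyl (2R,3S)-2-methyl-3-(triethylsilyloxy)-2-farnesylpentanoate | CC[C@H](O[Si](CC)(CC)CC)[C@@](C)(C/C=C(\C)CC/C=C(\C)CCC=C(C)C)C(=O)OC | intermediate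
6 | (2R,3S)-2-methyl-3-(triethylsilyloxy)-2-farnesylpentanal (not isolated) | CC[C@H](O[Si](CC)(CC)CC)[C@@](C)(C/C=C(\C)CC/C=C(\C)CCC=C(C)C)C=O | intermediate
7 | (3S,4S)-3-methyl-4-(triethylsilyloxy)-3-farnesylhex-1-yne | CC[C@H](O[Si](CC)(CC)CC)[C@@](C)(C/C=C(\C)CC/C=C(\C)CCC=C(C)C)C#C | intermediate
8 | (5S,6S)-5-methyl-6-(triethylsilyloxy)-5-farnesyloct-3-yn-2-one | CC[C@H](O[Si](CC)(CC)CC)[C@@](C)(C/C=C(\C)CC/C=C(\C)CCC=C(C)C)C#CC(C)=O | intermediate
9 | (5S,6S)-6-hydroxy-5-methyl-5-farnesyloct-3-yn-2-one | CC[C@H](O)[C@@](C)(C/C=C(\C)CC/C=C(\C)CCC=C(C)C)C#CC(C)=O | intermediate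
10 | (5S)-5-methyl-5-farnesyloct-3-yne-2,6-dione | CCC(=O)[C@@](C)(C/C=C(\C)CC/C=C(\C)CCC=C(C)C)C#CC(C)=O | intermediate
11 | dimethyl malonate | COC(=O)CC(=O)OC | starting material
12 | dimethyl 2-[(5S)-5-methyl-2,6-dioxo-5-farnesyloctan-4-ylidene]propanedioate (not isolated) | CCC(=O)[C@@](C)(C/C=C(\C)CC/C=C(\C)CCC=C(C)C)C(CC(C)=O)=C(C(=O)OC)C(=O)OC | intermediate
13 | methyl 6-methyl-2-oxo-4-[(2S)-3-oxo-2-farnesylpentan-2-yl]-2H-pyran-3-carboxylate (not isolated) | CCC(=O)[C@@](C)(C/C=C(\C)CC/C=C(\C)CCC=C(C)C)c1cc(C)oc(=O)c1C(=O)OC | intermediate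
14 | (5S)-8-hydroxy-3,5,7-trimethyl-5-farnesyl-1H-isochromene-1,6(5H)-dione | CC(C)=CCC/C(C)=C/CC/C(C)=C/C[C@]1(C)C(=O)C(C)=C(O)c2c1cc(C)oc2=O | target

**Total step count:** 8
**Longest linear sequence:** 8 steps (1 → 14)

**Steps most likely to fail**

Step 8 (Proposed new method). Conjugate addition at the neopentyl-type alkyne carbon may be slow, so that fragmentation by the methoxide set free (retro-Claisen loss of the propanoyl group, opening of the pyranone) overtakes ring closure. The fallback sets out from 10 and returns to the route at 14, using known chemistry. Methyl cyanoacetate and K2CO3 in MeCN should convert 10, by the known alkynone–cyanoacetate pyranone synthesis, into 6-methyl-2-oxo-4-[(2S)-3-oxo-2-farnesylpentan-2-yl]-2H-pyran-3-carbonitrile F1. LiN(SiMe3)2 in THF (−78 → 0 °C) then closes the same C7–C8 bond by Thorpe–Ziegler addition of the C7 enolate to the nitrile, which expels no alkoxide, to give (5S)-8-amino-3,5,7-trimethyl-5-farnesyl-1H-isochromene-1,6(5H)-dione F2. Hydrolysis of this vinylogous amide with dilute aqueous HCl in THF should give 14.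

Step 2. Enolisation of the α-branched alkoxide ester may be incomplete, the dianion may undergo retro-aldol cleavage on warming, and facial selectivity may erode in forming the quaternary centre. The fallback sets out from 2 and returns at 4. Racemic methyl 2-methyl-3-oxopentanoate F3 (purchased) is alkylated with 2 under chiral phase-transfer catalysis (C2-symmetric N-spiro binaphthyl quaternary ammonium bromide, solid Cs2CO3, toluene, −40 °C; the catalyst enantiomer that gives the R ester is used) to methyl (2R)-2-methyl-3-oxo-2-farnesylpentanoate F4. Reagent-controlled reduction with (R)-2-methyl-CBS-oxazaborolidine and catecholborane (toluene, −78 °C; catecholborane leaves the farnesyl alkenes alone) should give 4. The quaternary centre then comes from the catalyst and the carbinol from the reducing agent.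

Step 4. The neopentyl ester may be reduced too slowly or past the aldehyde stage, and homologation of the hindered aldehyde in basic methanol may be slow enough for loss of the silyl ether. The fallback sets out from 5 and returns at 8. LiAlH4 (Et2O, 0 °C) reduces 5 fully to (2S,3S)-2-methyl-3-(triethylsilyloxy)-2-farnesylpentan-1-ol F5. Dess–Martin oxidation gives aldehyde 6, now isolated. CBr4/PPh3 (CH2Cl2, 0 °C, Corey–Fuchs olefination) gives (3S,4S)-1,1-dibromo-3-methyl-4-(triethylsilyloxy)-3-farnesylhex-1-ene F6. n-BuLi (2.2 equiv, THF, −78 °C; Fritsch–Buttenberg–Wiechell rearrangement to the lithium acetylide) followed by N-methoxy-N-methylacetamide should give 8 directly, so that step 5 is absorbed.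

**Further compounds**
F1 | step 8 | 6-methyl-2-oxo-4-[(2S)-3-oxo-2-farnesylpentan-2-yl]-2H-pyran-3-carbonitrile | CCC(=O)[C@@](C)(C/C=C(\C)CC/C=C(\C)CCC=C(C)C)c1cc(C)oc(=O)c1C#N
F2 | step 8 | (5S)-8-amino-3,5,7-trimethyl-5-farnesyl-1H-isochromene-1,6(5H)-dione | CC(C)=CCC/C(C)=C/CC/C(C)=C/C[C@]1(C)C(=O)C(C)=C(N)c2c1cc(C)oc2=O
F3 | step 2 | methyl 2-methyl-3-oxopentanoate (racemic, purchased) | CCC(=O)C(C)C(=O)OC
F4 | step 2 | methyl (2R)-2-methyl-3-oxo-2-farnesylpentanoate | CCC(=O)[C@@](C)(C/C=C(\C)CC/C=C(\C)CCC=C(C)C)C(=O)OC
F5 | step 4 | (2S,3S)-2-methyl-3-(triethylsilyloxy)-2-farnesylpentan-1-ol | CC[C@H](O[Si](CC)(CC)CC)[C@@](C)(C/C=C(\C)CC/C=C(\C)CCC=C(C)C)CO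
F6 | step 4 | (3S,4S)-1,1-dibromo-3-methyl-4-(triethylsilyloxy)-3-farnesylhex-1-ene | CC[C@H](O[Si](CC)(CC)CC)[C@@](C)(C/C=C(\C)CC/C=C(\C)CCC=C(C)C)C=C(Br)Br
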